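**Strategy.** Salvianolic acid E is an unsymmetrical dimer of (R)-rosmarinic acid in which C2 of one caffeoyl catechol ring (the ring carbon between the C1 propenoate and the C3 hydroxyl) is bonded to the acrylate α-carbon (C8′) of the second caffeoyl unit. The route rests on this aryl–vinyl sp2–sp2 bond. A Suzuki–Miyaura coupling unites two fully elaborated, PMB-protected rosmarinate halves, a C2 aryl pinacol boronate and a (Z)-α-bromoacrylate, and carries the bromoalkene geometry stereospecifically into the (E)-2,3-diarylacrylate. Both halves come from one phosphorus ylide built on protected (R)-danshensu by Wittig olefination; one acidolysis then removes all ten PMB groups.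

Key step: step 10

Remark: PMB = 4-methoxybenzyl; sodium (R)-danshensu and 2-bromo-3-hydroxy-4-methoxybenzaldehyde are taken as catalogue compounds, and both (R) centres of the target are carried unchanged from the former (all acylations occur at oxygen, with retention).

**Step 1**
Reactants: 1 sodium (R)-danshensu [sodium (2R)-3-(3,4-dihydroxyphenyl)-2-hydroxypropanoate]
Product: 2 4-methoxybenzyl (2R)-3-[3,4-bis(4-methoxybenzyloxy)phenyl]-2-hydroxypropanoate
Conditions: PMBCl (3.3 equiv), K2CO3, n-Bu4NI (cat.), DMF, rt → 40 °C, N2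
Reagents that add atoms: 4-methoxybenzyl chloride, COc1ccc(CCl)cc1
Why: Williamson-type O-alkylation in which carbonate ionises only the two phenols, so these and the carboxylate are benzylated while the much less acidic secondary hydroxyl stays free and the (R) centre is not touched.

**Step 2**
Reactants: 2 protected danshensu alcohol; 3 bromoacetyl bromide
Product: 4 4-methoxybenzyl (2R)-2-(bromoacetoxy)-3-[3,4-bis(4-methoxybenzyloxy)phenyl]propanoate
Conditions: pyridine, CH2Cl2, −10 → 0 °C
Reagents that add atoms: none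
Why: O-acylation of the secondary alcohol by the acid bromide (nucleophilic acyl substitution) breaks only the O–H bond, so the carbinol configuration is retained.

**Step 3**
Reactants: 4 bromoacetate
Product: 6 4-methoxybenzyl (2R)-3-[3,4-bis(4-methoxybenzyloxy)phenyl]-2-[(triphenylphosphoranylidene)acetoxy]propanoate, via phosphonium bromide 5 (not isolated)
Conditions: PPh3, toluene, rt; then aq. Na2CO3/CH2Cl2, 0 °C
Reagents that add atoms: triphenylphosphine, c1ccc(cc1)P(c1ccccc1)c1ccccc1
Why: SN2 quaternisation of triphenylphosphine by the α-bromo ester and deprotonation of the acidic phosphonium CH2 should give the ester-stabilised Wittig ylide, which at or below room temperature does not attack the neighbouring ester carbonyl.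

**Step 4**
Reactants: 7 3,4-dihydroxybenzaldehyde
Product: 8 3,4-bis(4-methoxybenzyloxy)benzaldehyde
Conditions: PMBCl (2.3 equiv), K2CO3, n-Bu4NI (cat.), DMF, 50 °C
Reagents that add atoms: 4-methoxybenzyl chloride, COc1ccc(CCl)cc1
Why: Williamson etherification of both phenoxides with the activated benzylic chloride.

**Step 5**
Reactants: 6 ylide; 8 3,4-bis(4-methoxybenzyloxy)benzaldehyde
Product: 10 4-methoxybenzyl (2R)-2-{[(2Z)-2-bromo-3-[3,4-bis(4-methoxybenzyloxy)phenyl]prop-2-enoyl]oxy}-3-[3,4-bis(4-methoxybenzyloxy)phenyl]propanoate, via bromo ylide 9 (not isolated)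
Conditions: NBS (1.0 equiv), CH2Cl2, −20 °C; then 8, −20 → 40 °C
Reagents that add atoms: N-bromosuccinimide, O=C1CCC(=O)N1Br
Why: Electrophilic bromination of the nucleophilic ylide carbon by NBS (the succinimide anion removes the remaining α-proton) gives the bromo ylide, and its Wittig olefination, like that of other ester-stabilised ylides, places the ester trans to the aryl group and should therefore give the (Z)-α-bromoacrylate.

**Step 6**
Reactants: 11 2-bromo-3-hydroxy-4-methoxybenzaldehyde
Product: 12 2-bromo-3,4-dihydroxybenzaldehyde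
Conditions: BBr3 (2.5 equiv), CH2Cl2, −78 °C → rt; H2O
Reagents that add atoms: none
Why: Lewis-acid-mediated aryl methyl ether cleavage (BBr3 demethylation), to which the aryl bromide and the aldehyde are inert.

**Step 7**
Reactants: 12 2-bromo-3,4-dihydroxybenzaldehyde
Product: 13 2-bromo-3,4-bis(4-methoxybenzyloxy)benzaldehyde
Conditions: PMBCl (2.4 equiv), K2CO3, n-Bu4NI (cat.), DMF, 50 °C
Reagents that add atoms: 4-methoxybenzyl chloride, COc1ccc(CCl)cc1
Why: Williamson etherification; the hindered 3-phenoxide flanked by bromine is still alkylated by the reactive benzylic chloride.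

**Step 8**
Reactants: 13 2-bromo-3,4-bis(4-methoxybenzyloxy)benzaldehyde; 6 ylide
Product: 14 4-methoxybenzyl (2R)-2-{[(2E)-3-[2-bromo-3,4-bis(4-methoxybenzyloxy)phenyl]prop-2-enoyl]oxy}-3-[3,4-bis(4-methoxybenzyloxy)phenyl]propanoate
Conditions: toluene, 70 °C
Reagents that add atoms: none
Why: Wittig olefination with an ester-stabilised ylide is reliably (E)-selective with aromatic aldehydes, and the ortho bromine raises the electrophilicity of the aldehyde.

**Step 9**
Reactants: 14 aryl bromide
Product: 15 4-methoxybenzyl (2R)-2-{[(2E)-3-[3,4-bis(4-methoxybenzyloxy)-2-(4,4,5,5-tetramethyl-1,3,2-dioxaborolan-2-yl)phenyl]prop-2-enoyl]oxy}-3-[3,4-bis(4-methoxybenzyloxy)phenyl]propanoate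
Conditions: B2pin2 (1.5 equiv), XPhos Pd G2 (5 mol%), KOAc, 1,4-dioxane, 90 °C
Reagents that add atoms: bis(pinacolato)diboron, CC1(C)OB(OC1(C)C)B1OC(C)(C)C(C)(C)O1
Why: Miyaura borylation (oxidative addition of Pd(0) to the aryl bromide, acetate-assisted transmetalation with B2pin2, reductive elimination), in which the bulky biarylphosphine accommodates the two ortho substituents and acetate is too weak a base to affect the esters or the α-stereocentres.

**Step 10**
Reactants: 15 aryl pinacol boronate; 10 (Z)-α-bromoacrylate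
Product: 16 deca-PMB salvianolic acid E [4-methoxybenzyl (2R)-2-{[(2E)-3-[2-{(1E)-2-[3,4-bis(4-methoxybenzyloxy)phenyl]-1-({(2R)-3-[3,4-bis(4-methoxybenzyloxy)phenyl]-1-(4-methoxybenzyloxy)-1-oxopropan-2-yl}oxycarbonyl)ethenyl}-3,4-bis(4-methoxybenzyloxy)phenyl]prop-2-enoyl]oxy}-3-[3,4-bis(4-methoxybenzyloxy)phenyl]propanoate]
Conditions: SPhos Pd G3 (5 mol%), K3PO4 (3 equiv), toluene/H2O 10:1, 60 °C, degassed; 15 in slight excess
Reagents that add atoms: none
Why: Pd(0)/SPhos inserts with retention into the C(sp2)–Br bond of 10 (fast, because an α-bromoacrylate is an electron-poor vinyl halide), phosphate and water turn the pinacol boronate 15 into the ate species that transfers C2 of the central ring to the alkenylpalladium, and reductive elimination forms the C2–Cα bond and returns Pd(0). The closest known reaction type is the Suzuki–Miyaura coupling of (Z)-α-bromocinnamates and other α-haloacrylates with ortho-substituted arylboron reagents, which proceeds with retention of alkene geometry. No ring is closed and no stereocentre is created; the one stereochemical element formed, the trisubstituted alkene, is controlled by the geometry of 10, where Br is cis to the β-aryl group, so the incoming ring ends cis to that aryl group and the ester trans, which is the (E)-2,3-diarylacrylate of the target. The step needs chemoselectivity for the vinyl bromide over Heck-type insertion into either cinnamate and over protodeboronation of the doubly ortho-substituted, electron-rich boronate, and the bulky electron-rich dialkylbiarylphosphine is chosen because it accelerates transmetalation and reductive elimination at hindered centres. PMB ethers and esters are inert to Pd(0), and the mild phosphate base at 60 °C with little water should leave both acyloxy ester linkages and both (R) centres untouched.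

**Step 11**
Reactants: 16 deca-PMB salvianolic acid E
Product: 17 salvianolic acid E
Conditions: TFA/CH2Cl2 1:5, pentamethylbenzene (40 equiv), 0 °C → rt, Ar; reversed-phase chromatography
Reagents that add atoms: none
Why: Acidolytic SN1 cleavage of all eight PMB aryl ethers and both PMB esters, with the 4-methoxybenzyl cations intercepted by a large excess of non-basic pentamethylbenzene (Friedel–Crafts trapping) before they can alkylate the liberated catechols, while the ester linkages, both alkenes and the stereocentres are stable to anhydrous TFA.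

**Compound list**

1 | sodium (2R)-3-(3,4-dihydroxyphenyl)-2-hydroxypropanoate (sodium (R)-danshensu) | [Na+].[O-]C(=O)[C@H](O)Cc1ccc(O)c(O)c1 | starting material
2 | 4-methoxybenzyl (2R)-3-[3,4-bis(4-methoxybenzyloxy)phenyl]-2-hydroxypropanoate | O[C@H](Cc1ccc(OCc2ccc(OC)cc2)c(OCc2ccc(OC)cc2)c1)C(=O)OCc1ccc(OC)cc1 | intermediate
3 | bromoacetyl bromide | BrCC(Br)=O | starting material
4 | 4-methoxybenzyl (2R)-2-(bromoacetoxy)-3-[3,4-bis(4-methoxybenzyloxy)phenyl]propanoate | BrCC(=O)O[C@H](Cc1ccc(OCc2ccc(OC)cc2)c(OCc2ccc(OC)cc2)c1)C(=O)OCc1ccc(OC)cc1 | intermediate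
5 | triphenylphosphonium bromide of 4 (Ph3P+ on the acetate CH2) | [Br-].O=C(C[P+](c1ccccc1)(c1ccccc1)c1ccccc1)O[C@H](Cc1ccc(OCc2ccc(OC)cc2)c(OCc2ccc(OC)cc2)c1)C(=O)OCc1ccc(OC)cc1 | intermediate (not isolated)
6 | 4-methoxybenzyl (2R)-3-[3,4-bis(4-methoxybenzyloxy)phenyl]-2-[(triphenylphosphoranylidene)acetoxy]propanoate | O=C(C=P(c1ccccc1)(c1ccccc1)c1ccccc1)O[C@H](Cc1ccc(OCc2ccc(OC)cc2)c(OCc2ccc(OC)cc2)c1)C(=O)OCc1ccc(OC)cc1 | intermediate
7 | 3,4-dihydroxybenzaldehyde | O=Cc1ccc(O)c(O)c1 | starting material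
8 | 3,4-bis(4-methoxybenzyloxy)benzaldehyde | O=Cc1ccc(OCc2ccc(OC)cc2)c(OCc2ccc(OC)cc2)c1 | intermediate
9 | 4-methoxybenzyl (2R)-3-[3,4-bis(4-methoxybenzyloxy)phenyl]-2-[bromo(triphenylphosphoranylidene)acetoxy]propanoate | O=C(C(Br)=P(c1ccccc1)(c1ccccc1)c1ccccc1)O[C@H](Cc1ccc(OCc2ccc(OC)cc2)c(OCc2ccc(OC)cc2)c1)C(=O)OCc1ccc(OC)cc1 | intermediate (not isolated)
10 | 4-methoxybenzyl (2R)-2-{[(2Z)-2-bromo-3-[3,4-bis(4-methoxybenzyloxy)phenyl]prop-2-enoyl]oxy}-3-[3,4-bis(4-methoxybenzyloxy)phenyl]propanoate | Br/C(=C\c1ccc(OCc2ccc(OC)cc2)c(OCc2ccc(OC)cc2)c1)C(=O)O[C@H](Cc1ccc(OCc2ccc(OC)cc2)c(OCc2ccc(OC)cc2)c1)C(=O)OCc1ccc(OC)cc1 | intermediate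
11 | 2-bromo-3-hydroxy-4-methoxybenzaldehyde | O=Cc1ccc(OC)c(O)c1Br | starting material
12 | 2-bromo-3,4-dihydroxybenzaldehyde | O=Cc1ccc(O)c(O)c1Br | intermediate
13 | 2-bromo-3,4-bis(4-methoxybenzyloxy)benzaldehyde | O=Cc1ccc(OCc2ccc(OC)cc2)c(OCc2ccc(OC)cc2)c1Br | intermediate
14 | 4-methoxybenzyl (2R)-2-{[(2E)-3-[2-bromo-3,4-bis(4-methoxybenzyloxy)phenyl]prop-2-enoyl]oxy}-3-[3,4-bis(4-methoxybenzyloxy)phenyl]propanoate | O=C(/C=C/c1ccc(OCc2ccc(OC)cc2)c(OCc2ccc(OC)cc2)c1Br)O[C@H](Cc1ccc(OCc2ccc(OC)cc2)c(OCc2ccc(OC)cc2)c1)C(=O)OCc1ccc(OC)cc1 | intermediate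
15 | 4-methoxybenzyl (2R)-2-{[(2E)-3-[3,4-bis(4-methoxybenzyloxy)-2-(4,4,5,5-tetramethyl-1,3,2-dioxaborolan-2-yl)phenyl]prop-2-enoyl]oxy}-3-[3,4-bis(4-methoxybenzyloxy)phenyl]propanoate | O=C(/C=C/c1ccc(OCc2ccc(OC)cc2)c(OCc2ccc(OC)cc2)c1B1OC(C)(C)C(C)(C)O1)O[C@H](Cc1ccc(OCc2ccc(OC)cc2)c(OCc2ccc(OC)cc2)c1)C(=O)OCc1ccc(OC)cc1 | intermediate
16 | deca-PMB salvianolic acid E (all eight phenols as PMB ethers, both acids as PMB esters; (E)-cinnamate, (E)-2,3-diarylacrylate, both centres R) | O=C(/C=C/c1ccc(OCc2ccc(OC)cc2)c(OCc2ccc(OC)cc2)c1/C(=C\c1ccc(OCc2ccc(OC)cc2)c(OCc2ccc(OC)cc2)c1)C(=O)O[C@H](Cc1ccc(OCc2ccc(OC)cc2)c(OCc2ccc(OC)cc2)c1)C(=O)OCc1ccc(OC)cc1)O[C@H](Cc1ccc(OCc2ccc(OC)cc2)c(OCc2ccc(OC)cc2)c1)C(=O)OCc1ccc(OC)cc1 | intermediate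
17 | salvianolic acid E | O=C(/C=C/c1ccc(O)c(O)c1/C(=C\c1ccc(O)c(O)c1)C(=O)O[C@H](Cc1ccc(O)c(O)c1)C(=O)O)O[C@H](Cc1ccc(O)c(O)c1)C(=O)O | target

**Step count and risks**

Total step count: 11. Longest linear sequence: 7 steps (1 → 2 → 4 → 6 → 14 → 15 → 16 → 17, i.e. steps 1, 2, 3, 8, 9, 10, 11).

Steps most likely to fail:

Step 10. Transmetalation of the doubly ortho-substituted boronate may be slow, so that protodeboronation and homocoupling take over; the α-palladated acrylate may also lose its geometry, and the base may cleave or epimerise the acyloxy esters. The fallback forms the same bond by a base-free, water-free tin coupling and also avoids the boronate. It sets out from 14, which is stannylated with hexamethylditin and Pd(PPh3)4 in toluene at 100 °C to the aryl trimethylstannane F1. A CuI/CsF-promoted Stille coupling of F1 with 10 (Pd(PPh3)4, DMF, 45 °C) proceeds through tin-to-copper transmetalation and retains the vinyl geometry. It comes back to the route at 16.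

Step 5. Addition of the deactivated bromo ylide to the electron-rich aldehyde may be sluggish. That would give time for intramolecular Wittig closure onto the neighbouring PMB ester, for ring bromination by NBS and for incomplete (Z)-selectivity. The fallback makes the ester bond by acylation instead of olefination and sets out from 8. Commercial ethyl (triphenylphosphoranylidene)acetate is brominated with NBS to the simple reagent ethyl bromo(triphenylphosphoranylidene)acetate F2. F2 can be forced thermally with 8 to give ethyl (2Z)-2-bromo-3-[3,4-bis(4-methoxybenzyloxy)phenyl]prop-2-enoate F3, which is recrystallised to geometric purity. Saponification (LiOH, THF/H2O) gives the (Z)-α-bromo acid F4, and Steglich esterification of alcohol 2 with F4 (EDC, cat. DMAP, CH2Cl2) comes back to the route at 10.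

Step 9. Hydrodebromination may compete with slow borylation at the hindered C2 position of a substrate that already carries the ester linkages. The fallback introduces boron by lithiation on the simple arene and sets out from 13. The aldehyde is masked as the dimethyl acetal F5 (trimethyl orthoformate, PPTS, MeOH). Bromine–lithium exchange with n-BuLi in THF at −78 °C gives the aryllithium F6, which is trapped with 2-isopropoxy-4,4,5,5-tetramethyl-1,3,2-dioxaborolane to the acetal boronate F7. Mild hydrolysis (PPTS, wet acetone) releases the 2-formylaryl boronate F8, and Wittig olefination of F8 with ylide 6 (toluene, 60 °C) comes back to the route at 15.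

**Further compounds**

F1 | step 10 | 4-methoxybenzyl (2R)-2-{[(2E)-3-[3,4-bis(4-methoxybenzyloxy)-2-(trimethylstannyl)phenyl]prop-2-enoyl]oxy}-3-[3,4-bis(4-methoxybenzyloxy)phenyl]propanoate | O=C(/C=C/c1ccc(OCc2ccc(OC)cc2)c(OCc2ccc(OC)cc2)c1[Sn](C)(C)C)O[C@H](Cc1ccc(OCc2ccc(OC)cc2)c(OCc2ccc(OC)cc2)c1)C(=O)OCc1ccc(OC)cc1
F2 | step 5 | ethyl bromo(triphenylphosphoranylidene)acetate | CCOC(=O)C(Br)=P(c1ccccc1)(c1ccccc1)c1ccccc1
F3 | step 5 | ethyl (2Z)-2-bromo-3-[3,4-bis(4-methoxybenzyloxy)phenyl]prop-2-enoate | Br/C(=C\c1ccc(OCc2ccc(OC)cc2)c(OCc2ccc(OC)cc2)c1)C(=O)OCC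
F4 | step 5 | (2Z)-2-bromo-3-[3,4-bis(4-methoxybenzyloxy)phenyl]prop-2-enoic acid | Br/C(=C\c1ccc(OCc2ccc(OC)cc2)c(OCc2ccc(OC)cc2)c1)C(=O)O
F5 | step 9 | 2-bromo-1-(dimethoxymethyl)-3,4-bis(4-methoxybenzyloxy)benzene | COC(OC)c1ccc(OCc2ccc(OC)cc2)c(OCc2ccc(OC)cc2)c1Br
F6 | step 9 | [6-(dimethoxymethyl)-2,3-bis(4-methoxybenzyloxy)phenyl]lithium | COC(OC)c1ccc(OCc2ccc(OC)cc2)c(OCc2ccc(OC)cc2)c1[Li]
F7 | step 9 | 2-[6-(dimethoxymethyl)-2,3-bis(4-methoxybenzyloxy)phenyl]-4,4,5,5-tetramethyl-1,3,2-dioxaborolane | COC(OC)c1ccc(OCc2ccc(OC)cc2)c(OCc2ccc(OC)cc2)c1B1OC(C)(C)C(C)(C)O1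
F8 | step 9 | 3,4-bis(4-methoxybenzyloxy)-2-(4,4,5,5-tetramethyl-1,3,2-dioxaborolan-2-yl)benzaldehyde | O=Cc1ccc(OCc2ccc(OC)cc2)c(OCc2ccc(OC)cc2)c1B1OC(C)(C)C(C)(C)O1
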